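**Assumption:** (R)-epichlorohydrin is taken as a cheap, bought chiral C3 building block and is the only source of chirality. Later compounds use pterocarpan numbering (C6a, C11a).

## Retrosynthetic overview

1. Lespecyrtin E3 ⇐ MOM removal ⇐ one-pot double prenylation (C2 by Br/Li exchange, C10 by ortho-lithiation) of bromo-pterocarpan-chromene 19 ⇐ dimethylpyran ring built on the 8-OH of 17.
2. 17 ⇐ photochemical, redox-neutral cyclisation of isoflavan-quinone 15: forms O11–C11a, closes the dihydrofuran, sets C11a cis to C6a and frees the 8-OH.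
3. 15 ⇐ CAN ⇐ (3R)-isoflavan 14 ⇐ phenonium 1,2-aryl shift/Friedel–Crafts closure of (R)-alcohol 11: forms C6a–aryl with inversion and C11a–C11b.
4. 11 ⇐ aryl Grignard 6 + (R)-epichlorohydrin 5 + 4-bromoresorcinol 8.
5. Ring order: A and D rings bought → chroman pyran ring (step 5) → dihydrofuran ring (step 7) → dimethylpyran ring (step 8).

## Route

Step 1
Reactants: 1 4-bromo-2,5-dimethoxybenzaldehyde
Product: 3 4-bromo-2,5-dimethoxyphenol, via 4-bromo-2,5-dimethoxyphenyl formate 2 (not isolated)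
Conditions: mCPBA, CH2Cl2, 0 °C→rt; then K2CO3 (cat.), MeOH, rt
Reagents that add atoms: mCPBA, OOC(=O)c1cccc(Cl)c1
Why: Baeyer–Villiger (Dakin-type) oxidation of an electron-rich benzaldehyde gives the aryl formate by aryl migration, and methanolysis frees the phenol.

Step 2
Reactants: 3 4-bromo-2,5-dimethoxyphenol
Product: 4 1-bromo-2,5-dimethoxy-4-(methoxymethoxy)benzene
Conditions: NaH, MOMCl, DMF, 0 °C→rt
Reagents that add atoms: chloromethyl methyl ether (MOMCl), COCCl
Why: Williamson-type O-alkylation of the phenoxide (MOM protection); the MOM group later directs the C10 lithiation.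

Step 3
Reactants: 4 1-bromo-2,5-dimethoxy-4-(methoxymethoxy)benzene; 5 (R)-epichlorohydrin
Product: 7 (2R)-1-chloro-3-[2,5-dimethoxy-4-(methoxymethoxy)phenyl]propan-2-ol, via [2,5-dimethoxy-4-(methoxymethoxy)phenyl]magnesium bromide 6 (not isolated)
Conditions: Mg, THF, 45 °C; then CuI (10 mol %), 5, −40→0 °C; H2O
Reagents that add atoms: none
Why: Grignard formation followed by copper-catalysed SN2 opening of the epoxide at its CH2 terminus; the C–O stereocenter of 5 is not touched and becomes the (R)-carbinol.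

Step 4
Reactants: 7 (2R)-chlorohydrin; 8 4-bromoresorcinol (2 equiv)
Product: 11 (2R)-1-[4-bromo-3-(methoxymethoxy)phenoxy]-3-[2,5-dimethoxy-4-(methoxymethoxy)phenyl]propan-2-ol, via (2R)-2-[2,5-dimethoxy-4-(methoxymethoxy)benzyl]oxirane 9 (not isolated), via (2R)-1-(4-bromo-3-hydroxyphenoxy)-3-[2,5-dimethoxy-4-(methoxymethoxy)phenyl]propan-2-ol 10 (not isolated)
Conditions: K2CO3, DMF, 70 °C; then MOMCl, 0 °C→rt (one pot)
Reagents that add atoms: chloromethyl methyl ether (MOMCl), COCCl
Why: Intramolecular Williamson closure to epoxide 9, then opening at CH2 by the phenoxide para to Br (less hindered and more nucleophilic than the ortho-bromo OH), stereocenter untouched; K2CO3/MOMCl then protects only the remaining phenol.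

Step 5
Reactants: 11 (2R)-alcohol
Product: 14 (3R)-6-bromo-3-[2,5-dimethoxy-4-(methoxymethoxy)phenyl]-7-(methoxymethoxy)chroman, via (2R)-triflate of 11 12 (not isolated), via spiro[2.5]octadienyl (phenonium) triflate 13 (not isolated)
Conditions: Tf2O, 2,6-di-tert-butyl-4-methylpyridine, CH2Cl2 (0.02 M), −78→−20 °C
Reagents that add atoms: none
Why: Proposed new method: the secondary triflate ionises with anchimeric assistance of the trioxygenated aryl ring (ipso carbon para to OMOM, Ar1-3 participation) to phenonium ion 13 with inversion at the carbinol carbon, and the tethered aryl ether then opens 13 at the unsubstituted cyclopropane CH2 (6-(enolendo)-exo-tet, para to its OMOM) because closure at the substituted carbon is a Baldwin-disfavoured 5-(enolendo)-exo-tet and that carbon is deactivated by the β-aryloxy group, so the aryl ends on C3 with (R) configuration and the chroman is closed in the same operation; closest known chemistry is the stereospecific 1,2-aryl shift through phenonium ions (solvolysis, dehydrative Friedel–Crafts arylation of β-aryl alcohols) and the 6-endo epoxide–arene Friedel–Crafts cyclisation of aryl glycidyl ethers to 3-chromanols.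

Step 6
Reactants: 14 (3R)-isoflavan
Product: 15 2-[(3R)-6-bromo-7-(methoxymethoxy)chroman-3-yl]-5-(methoxymethoxy)-1,4-benzoquinone
Conditions: CAN, MeCN/H2O (3:1), 0 °C, 15 min
Reagents that add atoms: water, O
Why: CAN oxidative demethylation of the para-dimethoxy pair gives the p-quinone; the less electron-rich bromo-A ring and the MOM ethers survive the short, cold reaction, and C3 is not involved.

Step 7
Reactants: 15 isoflavan-quinone
Product: 17 (6aR,11aR)-2-bromo-3,9-bis(methoxymethoxy)-6a,11a-dihydro-6H-benzofuro[3,2-c]chromen-8-ol, via zwitterion (4-chromanyl cation/hydroquinone monoanion) 16 (not isolated)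
Conditions: hν (427 nm LED), degassed MeCN (5 mM), 20 °C
Reagents that add atoms: none
Why: Proposed new method: the excited quinone (n,π*) removes the benzylic C4–H through a six-membered transition state (intramolecular electron transfer/proton transfer or direct 1,5-hydrogen abstraction by the C2′ carbonyl oxygen, Norrish type II-like), and the biradical collapses via zwitterion 16 to the C4–O bond in a redox-neutral isomerisation where the 6/5 fusion can only be cis, so C11a (R) is set by C6a and the para carbonyl emerges as the free 8-OH; closest known reaction type is the photocyclisation of tert-alkyl-1,4-benzoquinones to 2,3-dihydrobenzofuran-5-ols (Norrish–Yang type) and the photoreduction of quinones by alkylarenes.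

Step 8
Reactants: 17 pterocarpan-8-ol
Product: 19 (6aR,11aR)-2-bromo-3,9-bis(methoxymethoxy)pterocarpan with a 2,2-dimethyl-2H-pyran fused at C7–C8 (O on C8), via 8-O-(2-methylbut-3-yn-2-yl) ether of 17 18 (not isolated)
Conditions: 3-chloro-3-methylbut-1-yne, K2CO3, KI (cat.), CuI (cat.), acetone, 56 °C; filter, evaporate; xylene, 140 °C
Reagents that add atoms: 3-chloro-3-methylbut-1-yne, CC(C)(Cl)C#C
Why: Copper-assisted O-propargylation, then aromatic propargyl Claisen rearrangement/1,5-H shift/oxa-6π electrocyclisation; C7 is the only free position ortho to O8, so the chromene forms regiospecifically.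

Step 9
Reactants: 19 bromo-pterocarpan-chromene
Product: 21 3,9-di-O-(methoxymethyl)lespecyrtin E3, via 2,10-dilithio derivative of 19 20 (not isolated)
Conditions: t-BuLi (3.3 equiv), TMEDA, THF, −78→−45 °C; CuI (cat.), prenyl bromide, −78→0 °C
Reagents that add atoms: prenyl bromide (1-bromo-3-methylbut-2-ene), CC(C)=CCBr
Why: Bromine–lithium exchange at C2 and directed ortho-metalation at C10 (the only D-ring C–H, flanked by OMOM and O11), then copper-catalysed SN2 allylation; the C2 aryllithium makes ring A anionic, which suppresses metalation of its C4–H.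

Step 10
Reactants: 21 di-MOM ether
Product: 22 lespecyrtin E3
Conditions: 3 M aq. HCl, MeOH, 45 °C
Reagents that add atoms: none
Why: Acid-catalysed acetal cleavage (MOM removal) under mild conditions commonly used for prenylated phenols; the cis-pterocarpan can only re-close cis if C11a ionises.

## Compound list

1 | 4-bromo-2,5-dimethoxybenzaldehyde | COc1cc(Br)c(OC)cc1C=O | starting material
2 | 4-bromo-2,5-dimethoxyphenyl formate | COc1cc(Br)c(OC)cc1OC=O | intermediate
3 | 4-bromo-2,5-dimethoxyphenol | COc1cc(Br)c(OC)cc1O | intermediate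
4 | 1-bromo-2,5-dimethoxy-4-(methoxymethoxy)benzene | COCOc1cc(OC)c(Br)cc1OC | intermediate
5 | (R)-epichlorohydrin | ClC[C@H]1CO1 | starting material
6 | [2,5-dimethoxy-4-(methoxymethoxy)phenyl]magnesium bromide | COCOc1cc(OC)c([Mg]Br)cc1OC | intermediate
7 | (2R)-1-chloro-3-[2,5-dimethoxy-4-(methoxymethoxy)phenyl]propan-2-ol | COCOc1cc(OC)c(C[C@@H](O)CCl)cc1OC | intermediate
8 | 4-bromoresorcinol | Oc1ccc(Br)c(O)c1 | starting material
9 | (2R)-2-[2,5-dimethoxy-4-(methoxymethoxy)benzyl]oxirane | COCOc1cc(OC)c(C[C@@H]2CO2)cc1OC | intermediate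
10 | (2R)-1-(4-bromo-3-hydroxyphenoxy)-3-[2,5-dimethoxy-4-(methoxymethoxy)phenyl]propan-2-ol | COCOc1cc(OC)c(C[C@@H](O)COc2ccc(Br)c(O)c2)cc1OC | intermediate
11 | (2R)-1-[4-bromo-3-(methoxymethoxy)phenoxy]-3-[2,5-dimethoxy-4-(methoxymethoxy)phenyl]propan-2-ol | COCOc1cc(OC)c(C[C@@H](O)COc2ccc(Br)c(OCOC)c2)cc1OC | intermediate
12 | (2R)-triflate of 11 | COCOc1cc(OC)c(C[C@@H](OS(=O)(=O)C(F)(F)F)COc2ccc(Br)c(OCOC)c2)cc1OC | intermediate
13 | phenonium (spiro[2.5]octadienyl) triflate, spiro centre unassigned | COC[O+]=C1C=C(OC)C2(C[C@H]2COc3ccc(Br)c(OCOC)c3)C=C1OC.[O-]S(=O)(=O)C(F)(F)F | intermediate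
14 | (3R)-6-bromo-3-[2,5-dimethoxy-4-(methoxymethoxy)phenyl]-7-(methoxymethoxy)chroman | COCOc1cc2OC[C@@H](c3cc(OC)c(OCOC)cc3OC)Cc2cc1Br | intermediate
15 | 2-[(3R)-6-bromo-7-(methoxymethoxy)chroman-3-yl]-5-(methoxymethoxy)-1,4-benzoquinone | O=C1C=C(OCOC)C(=O)C=C1[C@@H]1COc2cc(OCOC)c(Br)cc2C1 | intermediate
16 | zwitterion: 4-chromanyl cation (oxocarbenium form) with 2′-hydroxy-5′-oxidoaryl at C3 | COC[O+]=C1C=C2OC[C@H](C=C2C=C1Br)c1cc([O-])c(OCOC)cc1O | intermediate
17 | (6aR,11aR)-2-bromo-3,9-bis(methoxymethoxy)-6a,11a-dihydro-6H-benzofuro[3,2-c]chromen-8-ol | Brc1cc2c(cc1OCOC)OC[C@H]1c3cc(O)c(OCOC)cc3O[C@@H]21 | intermediate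
18 | (6aR,11aR)-2-bromo-3,9-bis(methoxymethoxy)-8-(2-methylbut-3-yn-2-yloxy)pterocarpan | Brc1cc2c(cc1OCOC)OC[C@H]1c3cc(OC(C)(C)C#C)c(OCOC)cc3O[C@@H]21 | intermediate
19 | (6aR,11aR)-2-bromo-3,9-bis(methoxymethoxy)pterocarpan with 2,2-dimethyl-2H-pyran fused at C7–C8 | Brc1cc2c(cc1OCOC)OC[C@H]1c3c4c(c(OCOC)cc3O[C@@H]21)OC(C)(C)C=C4 | intermediate
20 | 2,10-dilithio derivative of 19 | [Li]c1cc2c(cc1OCOC)OC[C@H]1c3c4c(c(OCOC)c([Li])c3O[C@@H]21)OC(C)(C)C=C4 | intermediate
21 | 3,9-di-O-(methoxymethyl)lespecyrtin E3 | CC(C)=CCc1cc2c(cc1OCOC)OC[C@H]1c3c4c(c(OCOC)c(CC=C(C)C)c3O[C@@H]21)OC(C)(C)C=C4 | intermediate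
22 | lespecyrtin E3, (6aR,11aR) | CC(C)=CCc1cc2c(cc1O)OC[C@H]1c3c4c(c(O)c(CC=C(C)C)c3O[C@@H]21)OC(C)(C)C=C4 | target

## Step count and risks

Total steps: 10. Longest linear sequence: 10.

**Step 5 (proposed new step).** Risks are methoxy-oxygen (MeO-5) participation of the 2′-OMe, elimination, or opening of the phenonium ion at the wrong carbon. The fallback uses known chemistry, sets out from 8 (with Grignard 6) and comes back at 14. 4-Bromoresorcinol 8 is O-allylated at the OH para to Br (allyl bromide, K2CO3) to 5-(allyloxy)-2-bromophenol F1, then MOM-protected to 4-(allyloxy)-1-bromo-2-(methoxymethoxy)benzene F2. Cross-metathesis (Grubbs II) with bought (R)-but-3-en-2-ol gives (2R,3E)-5-[4-bromo-3-(methoxymethoxy)phenoxy]pent-3-en-2-ol F3, which is esterified to its pyridine-2-carboxylate F4. Copper-mediated anti-SN2′ substitution with Grignard 6 (CuBr·SMe2) transfers the stereocenter to the aryl-bearing carbon and gives the (R,E)-2-aryl-pent-3-enyl aryl ether F5. Ozonolysis with NaBH4 work-up gives (2S)-3-[4-bromo-3-(methoxymethoxy)phenoxy]-2-[2,5-dimethoxy-4-(methoxymethoxy)phenyl]propan-1-ol F6. Its primary triflate F7 (Tf2O, hindered pyridine) closes the chroman by intramolecular Friedel–Crafts alkylation to 14 without touching the stereocenter.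

**Step 7 (proposed new step).** Risks are low photoreactivity of the alkoxyquinone, hydrogen abstraction from the MOM CH2 or chroman C2–H, and secondary photo-oxidation of the product. The fallback uses known chemistry, sets out from 15 and comes back at 17. Quinone 15 is reduced (Na2S2O4) to the hydroquinone 2-[(3R)-6-bromo-7-(methoxymethoxy)chroman-3-yl]-5-(methoxymethoxy)benzene-1,4-diol F8. The less hindered 5′-OH is pivaloylated (PivCl, pyridine, −20 °C) to the 5′-O-pivalate F9. DDQ oxidative cyclisation of this 2′-hydroxyisoflavan (hydride abstraction at C4, trapping by the 2′-OH, cis-fusion dictated by C3) gives (6aR,11aR)-2-bromo-3,9-bis(methoxymethoxy)pterocarpan-8-yl pivalate F10. K2CO3/MeOH then gives 17.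

**Step 9.** Risks are incomplete C10 metalation, base-induced opening of the benzylic ether, and O/C scrambling. The fallback replaces lithiation by halogenation and cross-coupling, sets out from 18 (isolated instead of telescoped) and comes back at 21. NBS brominates the D-ring position flanked by two oxygens to give the 10-bromo propargyl ether F11. Thermal Claisen/electrocyclisation (xylene, 140 °C) gives the 2,10-dibromo pterocarpan-chromene F12. Double Stille coupling with tributyl(3-methylbut-2-enyl)stannane (Pd(PPh3)4, DMF, 100 °C) gives 21.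

## Further compounds

F1 | step 5 | 5-(allyloxy)-2-bromophenol | C=CCOc1ccc(Br)c(O)c1
F2 | step 5 | 4-(allyloxy)-1-bromo-2-(methoxymethoxy)benzene | C=CCOc1ccc(Br)c(OCOC)c1
F3 | step 5 | (2R,3E)-5-[4-bromo-3-(methoxymethoxy)phenoxy]pent-3-en-2-ol | C[C@@H](O)/C=C/COc1ccc(Br)c(OCOC)c1
F4 | step 5 | (2R,3E)-5-[4-bromo-3-(methoxymethoxy)phenoxy]pent-3-en-2-yl pyridine-2-carboxylate | C[C@@H](OC(=O)c1ccccn1)/C=C/COc1ccc(Br)c(OCOC)c1
F5 | step 5 | 1-{(2R,3E)-1-[4-bromo-3-(methoxymethoxy)phenoxy]pent-3-en-2-yl}-2,5-dimethoxy-4-(methoxymethoxy)benzene | C/C=C/[C@@H](COc1ccc(Br)c(OCOC)c1)c1cc(OC)c(OCOC)cc1OC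
F6 | step 5 | (2S)-3-[4-bromo-3-(methoxymethoxy)phenoxy]-2-[2,5-dimethoxy-4-(methoxymethoxy)phenyl]propan-1-ol | OC[C@@H](COc1ccc(Br)c(OCOC)c1)c1cc(OC)c(OCOC)cc1OC
F7 | step 5 | (2R)-3-[4-bromo-3-(methoxymethoxy)phenoxy]-2-[2,5-dimethoxy-4-(methoxymethoxy)phenyl]propyl triflate | FC(F)(F)S(=O)(=O)OC[C@@H](COc1ccc(Br)c(OCOC)c1)c1cc(OC)c(OCOC)cc1OC
F8 | step 7 | 2-[(3R)-6-bromo-7-(methoxymethoxy)chroman-3-yl]-5-(methoxymethoxy)benzene-1,4-diol | COCOc1cc2OC[C@@H](c3cc(O)c(OCOC)cc3O)Cc2cc1Br
F9 | step 7 | 5-[(3R)-6-bromo-7-(methoxymethoxy)chroman-3-yl]-4-hydroxy-2-(methoxymethoxy)phenyl pivalate | COCOc1cc2OC[C@@H](c3cc(OC(=O)C(C)(C)C)c(OCOC)cc3O)Cc2cc1Br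
F10 | step 7 | (6aR,11aR)-2-bromo-3,9-bis(methoxymethoxy)pterocarpan-8-yl pivalate | Brc1cc2c(cc1OCOC)OC[C@H]1c3cc(OC(=O)C(C)(C)C)c(OCOC)cc3O[C@@H]21
F11 | step 9 | (6aR,11aR)-2,10-dibromo-3,9-bis(methoxymethoxy)-8-(2-methylbut-3-yn-2-yloxy)pterocarpan | Brc1cc2c(cc1OCOC)OC[C@H]1c3cc(OC(C)(C)C#C)c(OCOC)c(Br)c3O[C@@H]21
F12 | step 9 | (6aR,11aR)-2,10-dibromo-3,9-bis(methoxymethoxy)pterocarpan with 2,2-dimethyl-2H-pyran fused at C7–C8 | Brc1cc2c(cc1OCOC)OC[C@H]1c3c4c(c(OCOC)c(Br)c3O[C@@H]21)OC(C)(C)C=C4
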